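In a closed flask the charge is conserved: starting material, target and whatever target turns into add up to what went in, and the enzyme stays. After their peaks the readings of each earlier run fall with no level showing, so I take the end state to hold no target. What matters is how far along each set-up is when read.

| flask | starting material | enzyme | remark | time |
|---|---|---|---|---|
| Tuesday's | 20 mM | 0.13 µM | run made earlier |  |
| Sunday's | 20 mM | 0.087 µM | run made earlier |  |
| Saturday's | 20 mM | 0.20 µM | run made earlier |  |
| blue | 20 mM | 0.13 µM | everything together in a closed stirred flask, run for 15 min | 15 min |
| teal | 20 mM (fed, over 12.0 min) | 0.13 µM | all but starting material at the start; starting material goes in evenly over 12.0 min, the run ends at 15 min | 15 min |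
| grey | 20 mM | 0.13 µM | a single well-mixed tank run continuously and read at steady state, 45.0 min in it on average |  |
| green | 20 mM | 0.13 µM | a single well-mixed tank run continuously and read at steady state, 15 min in it on average |  |

- Tuesday's (time / min: target / %): 0.500: 12; 1.33: 29; 2.50: 51; 4.00: 64; 5.00: 61; 8.00: 40; 10.0: 29
- Sunday's (time / min: target / %): 0.667: 10; 1.00: 13; 1.50: 21; 2.50: 32; 4.00: 45; 6.00: 53; 10.0: 37
- Saturday's (time / min: target / %): 1.33: 43; 2.50: 70; 4.00: 66; 5.00: 58; 6.00: 50; 8.00: 36; 10.0: 20

(standard deviation of a reading: 2 percentage points)

- the stated concentrations are those of everything mixed, before any reaction; amounts are the same in each set-up
- the earlier runs were read with a standard deviation of 2 percentage points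
- the feed brings no volume worth counting
- the earlier runs were made in a closed, stirred flask

* the set-up with the highest amount of target at the outlet or at the end, in percent of the starting material put in ("none" if the first two lie within 2 percentage points) (blue / teal / grey / green / none)
* amount of target at the outlet or at the end, in percent of the starting material put in, blue
* amount of target at the outlet or at the end, in percent of the starting material put in, teal
* amount of target at the outlet or at the end, in percent of the starting material put in, grey
* amount of target at the outlet or at the end, in percent of the starting material put in, green

All four set-ups carry Tuesday's 0.13 µM of enzyme, so Tuesday's run serves. Its first reading shows a pace that would cover the charge in 4.17 min. Between 2.50 min and 4.00 min the net rise is slower by a factor of 2.77, and later it turns negative. From 8.00 min to 10.0 min, c_target falls from 40% to 29%. I read this as first-order loss with a constant of 0.161 /min, scatter included. Its inverse, 6.22 min, is the mean lifetime of target, the time in which loss shrinks target by a factor e. The fill time is shorter than this lifetime, so target builds first and loss then takes over.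

Blue has Tuesday's charge and enzyme, and I count the 5.00 min after Tuesday's last reading as loss with no further formation. They multiply target by 0.448, so my figure for blue is 13.0%. In teal, counting each portion as reacting on arrival, I get 27.3%. I hold this as a low figure: a portion reacting after its arrival is younger at the end than I count it. In a tank, outflow competes with loss, and the share of reacted material kept as target is one over one plus residence time per lifetime. Counting the whole charge as reacted, I get 12.1% for grey and 29.3% for green.

The forecast gives blue 13%, teal 31%, grey 13% and green 29%. It puts teal first and calls that close “though this is close”. Its teal stands above mine, and my figures leave teal against green open.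

The flask gives blue 13.7%, teal 31.7%, grey 12.0% and green 28.0%, with teal first, ahead of green by 3.7 percentage points at a margin of 2 points.

    target → over-reaction product (k = 0.160 /min)
    starting material + enzyme → target + enzyme, rate k2*[starting material]*[enzyme]/(1 + ([starting material]/Km2)) (3.50 mM, k = 2.10 × 10⁵ /M/s)

The half-life of target by its conversion into over-reaction product alone, 4.3 min, is shorter than blue's 15 min, and those 15 min span 2.41 of the lifetimes read from Tuesday's run. In green, 0.993 mM of starting material stands in the tank, so 95.0% has reacted, and the lifetime then gives 27.9% of target, where the tank holds 28.0%.

The numbers in the tables are calculated with made-up constants; scatter was added.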